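**Assumptions:** The target is planar and has no stereogenic element, so the request for a single enantiomer is met by the one achiral compound and no step has to control configuration. 3,4,5-Tribromoaniline is taken as a catalogue compound.

## Analysis of the target

1. The target is a 1H-indole: a benzene ring (C3a–C4–C5–C6–C7–C7a) fused to a pyrrole ring (N1–C2–C3–C3a–C7a). Every position except N1–H and C7–H carries a heteroatom substituent.
2. There is no stereocenter, axis or plane of chirality, so the problem is one of regiochemistry and chemoselectivity.
3. The benzene ring bears three contiguous bromines at C4, C5 and C6. This pattern runs against the innate substitution preference of an indole, and C4–Br sits in peri contact with the C3 substituent.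
4. The pyrrole ring bears two identical SMe groups at C2 and C3, which makes C2=C3 an electron-rich, easily oxidised N,S-substituted alkene.
5. The sensitive groups work against each other. Electrophilic bromine oxidises thioethers, organolithium reagents used to make C–S bonds exchange with C–Br, and C–Br bonds can enter palladium(0) chemistry.
6. The feature exploited is that the molecule consists of two halves with hidden symmetry. The atoms S–C2=C3–S map onto a symmetric alkyne. The atoms N1, C7a, C7, C6(Br), C5(Br), C4(Br) and C3a map onto an aniline with a mirror plane through C7a and C5, in which C3a and C7 are equivalent.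
7. Cutting N1–C2 and C3–C3a separates exactly these two halves, and the cut carbon of the aniline half is then singled out by one trivial functionalisation.

## Retrosynthetic reasoning

**Disconnection 1 (8 to 6 + 4, through 7).**
- The bonds N1–C2 and C3–C3a of 8 are cut together.
- Cutting the C–S bonds would leave a tribromoindole that needs its own ring synthesis and two unequal sulfenylations. Cutting the C–Br bonds would leave a regiochemical problem with no handle.
- The chosen cut leaves all five heteroatom substituents on the fragments. It builds the whole pyrrole ring in one operation and brings in C2, C3 and both sulfur atoms as one piece.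
- Because 4 has two identical ends, the orientation of the alkyne, which is the usual weakness of this kind of annulation, is no longer an issue.
- The forward reaction is a palladium-catalysed heteroannulation through the vinylpalladium species 7. It has to distinguish one C–I bond from three C–Br bonds and has to tolerate thioether sulfur.

**Disconnection 2 (6 to 5).**
- The C–I bond of 6 is cut.
- In 5 the para position is occupied by bromine and the two ortho positions are related by the mirror plane, so an electrophilic iodine source can give only one mono-iodide.
- The forward step fixes the later C3a. It only has to stop after one iodination.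

**Disconnection 3 (4 to 3, 2 and 1).**
- Both C(sp)–S bonds of 4 are cut, giving the C2 dianion 3 and a methylsulfenyl-transfer reagent.
- 3 comes from the bulk solvent 1 by elimination to 2 and twofold halogen–metal exchange, all in one flask.
- The gain is a two-carbon building block in one operation from a weighable liquid. The forward step has to sulfenylate both ends.

## Alternatives that were turned down

**Alternative 1: the textbook route, C–S and C–Br disconnections on the intact indole.**
- *Forward steps:* Indole is sulfenylated at C3 and then at C2 to give 2,3-bis(methylsulfanyl)-1H-indole A1, which is then brominated three times.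
- *Regiochemistry:* With C2 and C3 blocked, attack goes to C5 and C6 and then has to choose between C4 and C7. C4 is shielded by the peri C3–SMe group, and each new bromine must enter next to a deactivating one, so nothing in A1 enforces the 4,5,6 pattern.
- *Chemoselectivity:* Electrophilic bromine also attacks the thioethers, through bromosulfonium formation, oxidation and ipso loss of sulfur at C3.
- *Reverse order:* Sulfenylation of 4,5,6-tribromo-1H-indole A2 solves the bromine pattern. However, A2 needs its own ring synthesis from 5. The two SMe groups then enter one at a time, the first next to the peri C4–Br and the second on a deactivated ring. Lithiation at C2 is excluded by the C–Br bonds.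
- *Step economy:* This costs at least twice the number of steps of the chosen route.

**Alternative 2: cutting N1–C2 and C3–S, a sulfenylative 5-endo-dig cyclisation.**
- *Forward key step:* 3,4,5-Tribromo-2-[(methylsulfanyl)ethynyl]aniline A3 is treated with an MeS+ source. Sulfur adds to the aryl-bearing alkyne carbon, and nitrogen closes onto the sulfur-stabilised cationic carbon. The polarity is matched.
- *Economy:* The same two ring bonds are made in separate operations. A3 needs a cross-coupling of 6 with a volatile mono-thio alkyne, or an alkynylation, desilylation and thiolation sequence, and the two SMe groups come from two different reagents.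
- *Nitrogen:* The free NH2 group would be sulfenylated at nitrogen, so a protecting group is needed. The very weakly nucleophilic tribromoaniline nitrogen is then a poor partner for ring closure.
- *Verdict:* More steps for the same bonds.

**Alternative 3: cutting C2–C3, a carbanion–isothiocyanate closure.**
- *Forward steps:* 5 is ortho-alkylated through an azasulfonium [2,3] shift with dimethyl sulfide to give 3,4,5-tribromo-2-[(methylsulfanyl)methyl]aniline A4. Thiophosgene converts A4 into 1,2,3-tribromo-5-isothiocyanato-4-[(methylsulfanyl)methyl]benzene A5. A strong base generates the α-thio benzylic anion, which adds to the N=C=S carbon to give sodium 4,5,6-tribromo-3-(methylsulfanyl)-1H-indole-2-thiolate A6. Methyl iodide caps A6.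
- *Reason turned down:* The benzylic CH2 needs an amide or hydride base. Such a base can migrate or remove halogen on a tribromoarene and can add to the isothiocyanate.
- *Step economy:* The route has four linear steps, uses thiophosgene, and again introduces the two sulfur atoms separately.

Key step: step 3

## Route

Step 1
Reactants: 1 trichloroethylene
Product: 4 bis(methylsulfanyl)acetylene, via dichloroacetylene 2 (not isolated), via dilithium acetylide 3 (not isolated)
Conditions: n-BuLi (3.0 equiv), Et2O, −78 °C to rt; then MeSSO2Me (2.1 equiv), THF, −78 °C to rt; distillation under reduced pressure
Reagents that add atoms: S-methyl methanethiosulfonate, CSS(C)(=O)=O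
Why: Deprotonation of 1 with loss of LiCl gives 2, which never accumulates because excess n-BuLi converts it by twofold chlorine–lithium exchange into finely divided, reactive 3, a known entry to this dianion. Electrophilic sulfenylation of an acetylide by a thiosulfonate is a standard C(sp)–S bond formation, and the methanesulfinate leaving group does not add to the thioalkyne as a thiolate could.

Step 2
Reactants: 5 3,4,5-tribromoaniline
Product: 6 3,4,5-tribromo-2-iodoaniline
Conditions: NIS (1.0 equiv), TFA (0.2 equiv), MeCN, 0 °C to rt, dark
Reagents that add atoms: N-iodosuccinimide, O=C1CCC(=O)N1I
Why: Electrophilic aromatic iodination directed by NH2, in which the para position is blocked by bromine, the two ortho positions are equivalent by the mirror plane of 5, and the bromines at C3 and C5 direct to the same carbons, so only one mono-iodide can form. One equivalent of NIS and the low temperature should hold back the second iodination.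

Step 3
Reactants: 6 3,4,5-tribromo-2-iodoaniline; 4 bis(methylsulfanyl)acetylene (1.5 equiv)
Product: 8 4,5,6-tribromo-2,3-bis(methylsulfanyl)-1H-indole, via (E)-[2-(2-amino-4,5,6-tribromophenyl)-1,2-bis(methylsulfanyl)ethenyl]palladium(II) iodide 7 (not isolated)
Conditions: Pd(OAc)2 (10 mol %), LiCl (1 equiv), K2CO3 (3 equiv), degassed DMF, 80 °C, stopped when 6 is consumed
Reagents that add atoms: none
Why: Proposed new method: the Larock heteroannulation is carried over to a 1,2-bis(alkylsulfanyl)alkyne, an alkyne class for which this annulation has no close precedent; the closest known reaction type is the Larock indole synthesis of o-iodoanilines with dialkyl-, diaryl- and silylalkynes, and addition of an aryl–metal bond across an alkynyl sulfide is a known elementary step. Pd(0) inserts into the C–I bond of 6, alkyne 4 binds and inserts syn into the aryl–Pd bond (C3a–C3 formed) to give 7, carbonate takes up HI while nitrogen binds to palladium, and C–N reductive elimination (N1–C2 formed) releases 8 and Pd(0). The one ring that closes is the pyrrole ring, in a formal [3+2] annulation whose closing event is reductive elimination from a six-membered azapalladacycle that contracts to the five-membered ring, so no 5-endo-dig attack on a free alkyne is needed. No stereocenter is formed; the only geometric element is the E double bond of 7 (aryl and palladium cis), fixed by the syn insertion, and this geometry holds the NH2 group within reach of palladium. Chemoselectivity for C–I over the three C–Br bonds is needed and rests on the much faster oxidative addition of the weaker C–I bond under phosphine-free chloride conditions, under which aryl bromides do not normally enter this annulation, and on stopping the reaction when 6 is used up. The orientation of the alkyne, the usual weak point of this reaction, is no issue because both ends of 4 are the same, and the site on the benzene ring is fixed by the iodine of 6. The three bromines make the NH2 group more acidic, which should ease N–Pd bond formation, and SMe is a small substituent, so insertion next to the bromine that becomes C4–Br should stay feasible. Thioether binding to palladium is countered by chloride as a competing ligand, the polar solvent and the raised catalyst loading.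

## Compound list

1 | trichloroethylene (1,1,2-trichloroethene) | ClC=C(Cl)Cl | starting material
2 | dichloroacetylene | ClC#CCl | intermediate
3 | dilithium acetylide | [Li]C#C[Li] | intermediate
4 | bis(methylsulfanyl)acetylene (1,2-bis(methylsulfanyl)ethyne) | CSC#CSC | intermediate
5 | 3,4,5-tribromoaniline | Nc1cc(Br)c(Br)c(Br)c1 | starting material
6 | 3,4,5-tribromo-2-iodoaniline | Nc1cc(Br)c(Br)c(Br)c1I | intermediate
7 | (E)-[2-(2-amino-4,5,6-tribromophenyl)-1,2-bis(methylsulfanyl)ethenyl]palladium(II) iodide, ancillary ligands omitted | CS/C([Pd]I)=C(\SC)c1c(N)cc(Br)c(Br)c1Br | intermediate
8 | 4,5,6-tribromo-2,3-bis(methylsulfanyl)-1H-indole | CSc1[nH]c2cc(Br)c(Br)c(Br)c2c1SC | target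

## Step count and risk

Total step count: 3. Longest linear sequence: 2 steps (5 to 6 to 8). The branch 1 to 4 to 8 also has two steps.

**Step 3 (key step, Proposed new method).**
- *What may go wrong:*
  - Loss of catalyst activity through sulfur binding. The two neighbouring SMe groups of the product can chelate palladium as it accumulates.
  - Cleavage of a C(sp)–S bond of the alkyne by Pd(0), with transfer of methylthiolate to the arylpalladium species instead of insertion.
  - Slow insertion, because the arylpalladium centre is flanked by NH2 and Br.
  - Onset of oxidative addition into C–Br bonds towards the end of the reaction, with debromination or oligomerisation.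
- *Fallback:* It uses known chemistry only, sets out from 5 and comes back at 8. It replaces the annulation by a Gassman oxindole synthesis in which the sulfur normally discarded is kept as the C3 substituent.
  - 5 is N-chlorinated with t-BuOCl (CH2Cl2, −70 °C) to give N-chloro-3,4,5-tribromoaniline F1.
  - Ethyl (methylsulfanyl)acetate converts F1 into (2-ethoxy-2-oxoethyl)(methyl)[(3,4,5-tribromophenyl)amino]sulfonium chloride F2.
  - Triethylamine forms the ylide, and a Sommelet–Hauser type [2,3] shift to either of the two equivalent ortho carbons gives racemic ethyl 2-(2-amino-4,5,6-tribromophenyl)-2-(methylsulfanyl)acetate F3.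
  - Dilute acid closes the lactam to give racemic 4,5,6-tribromo-3-(methylsulfanyl)-1,3-dihydro-2H-indol-2-one F4.
  - Lawesson's reagent in warm toluene gives racemic 4,5,6-tribromo-3-(methylsulfanyl)-1,3-dihydro-2H-indole-2-thione F5.
  - S-Methylation with MeI and K2CO3 in acetone aromatises F5 to 8 and erases the transient C3 stereocenter.

**Step 2.**
- *What may go wrong:* Over-iodination at the second ortho carbon. It stays activated by NH2 and is only slightly deactivated by the first iodine, so a mixture that is hard to separate could carry a second reactive C–I bond into step 3. Oxidation at nitrogen is a minor risk.
- *Fallback:* It sets out from 5 and comes back at 6. It changes from electrophilic substitution to deprotonative metalation, where the amount of base limits the reaction to one site.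
  - 5 is converted with NaHMDS and Boc2O into tert-butyl (3,4,5-tribromophenyl)carbamate F6.
  - TMPMgCl·LiCl (2.2 equiv, THF, −20 °C) removes N–H and then the C–H flanked by the carbamate and bromine, without bromine–metal exchange.
  - Iodine then gives tert-butyl (3,4,5-tribromo-2-iodophenyl)carbamate F7.
  - TFA in CH2Cl2 sets 6 free.

**Step 1.**
- *What may go wrong:* Incomplete second sulfenylation, because 3 reacts as a suspension. Loss of the fairly volatile product on isolation, and addition of nucleophiles across the electron-rich triple bond.
- *Fallback:* It sets out from 1 and comes back at 4. It builds the two C–S bonds one after the other, the first with nucleophilic and the second with electrophilic sulfur, through a soluble mono-anion.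
  - 1 reacts with NaSMe in THF, by elimination and anti addition, to give (E)-1,2-dichloro-1-(methylsulfanyl)ethene F8.
  - n-BuLi (2 equiv, −78 °C) effects elimination and chlorine–lithium exchange to give lithium (methylsulfanyl)acetylide F9.
  - S-Methyl methanethiosulfonate converts F9 into 4.

## Further compounds

F1 | step 3 | N-chloro-3,4,5-tribromoaniline | ClNc1cc(Br)c(Br)c(Br)c1
F2 | step 3 | (2-ethoxy-2-oxoethyl)(methyl)[(3,4,5-tribromophenyl)amino]sulfonium chloride | CCOC(=O)C[S+](C)Nc1cc(Br)c(Br)c(Br)c1.[Cl-]
F3 | step 3 | ethyl 2-(2-amino-4,5,6-tribromophenyl)-2-(methylsulfanyl)acetate (racemic) | CCOC(=O)C(SC)c1c(N)cc(Br)c(Br)c1Br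
F4 | step 3 | 4,5,6-tribromo-3-(methylsulfanyl)-1,3-dihydro-2H-indol-2-one (racemic) | CSC1C(=O)Nc2cc(Br)c(Br)c(Br)c12
F5 | step 3 | 4,5,6-tribromo-3-(methylsulfanyl)-1,3-dihydro-2H-indole-2-thione (racemic) | CSC1C(=S)Nc2cc(Br)c(Br)c(Br)c12
F6 | step 2 | tert-butyl (3,4,5-tribromophenyl)carbamate | CC(C)(C)OC(=O)Nc1cc(Br)c(Br)c(Br)c1
F7 | step 2 | tert-butyl (3,4,5-tribromo-2-iodophenyl)carbamate | CC(C)(C)OC(=O)Nc1cc(Br)c(Br)c(Br)c1I
F8 | step 1 | (E)-1,2-dichloro-1-(methylsulfanyl)ethene | CS/C(Cl)=C\Cl
F9 | step 1 | lithium (methylsulfanyl)acetylide | [Li]C#CSC
A1 | alternative 1 | 2,3-bis(methylsulfanyl)-1H-indole | CSc1[nH]c2ccccc2c1SC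
A2 | alternative 1 | 4,5,6-tribromo-1H-indole | Brc1cc2[nH]ccc2c(Br)c1Br
A3 | alternative 2 | 3,4,5-tribromo-2-[(methylsulfanyl)ethynyl]aniline | CSC#Cc1c(N)cc(Br)c(Br)c1Br
A4 | alternative 3 | 3,4,5-tribromo-2-[(methylsulfanyl)methyl]aniline | CSCc1c(N)cc(Br)c(Br)c1Br
A5 | alternative 3 | 1,2,3-tribromo-5-isothiocyanato-4-[(methylsulfanyl)methyl]benzene | CSCc1c(N=C=S)cc(Br)c(Br)c1Br
A6 | alternative 3 | sodium 4,5,6-tribromo-3-(methylsulfanyl)-1H-indole-2-thiolate | CSc1c([S-])[nH]c2cc(Br)c(Br)c(Br)c12.[Na+]
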